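## Structural features

The target 25 holds three five-membered oxygen rings on one chain. Ring A is a 3-methyl-4-hydroxyfuran-2(5H)-one (a tetronic acid) with an exocyclic double bond at C5. Ring B is a furan substituted at both β-carbons (C3 and C4) and at neither α-carbon. Ring C is a furan-3-yl group tied to C4 of ring B through a single CH2. Rings A and B are joined by a nine-carbon chain, C1′ (the ylidene carbon on C5 of ring A) to C9′ (bound to C3 of ring B). The chain carries a (6′E) trisubstituted and an (8′E) disubstituted alkene conjugated with ring B, a methyl group on C6′, and the only stereocenter, C2′ (S), which bears the second methyl group. No stereocenter stands next to another, but C2′ is allylic to the (Z)-C5=C1′ bond and sits α to the carbonyl group in any aldehyde precursor, so it can be lost by enolization; three alkene geometries must also be right. The furans are sensitive to acid, oxidants and electrophilic halogen, the furyl diene to acid, light and oxygen, and the tetronic acid is acidic, chelating and, as its enol ether, electrophilic at C4 and C1′. The real difficulty is the β,β′-pattern of ring B, because substitution or metalation of a furan goes to the α-positions; behind it come the three geometries and a lone stereocenter with no neighbour to direct it. The key step uses the C3–C4 bond of ring B: the carbon that becomes C3 (carrying an ester, later C9′) attacks as a radical the alkyne carbon that becomes C4, and the distal alkyne carbon becomes the CH2 between rings B and C.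

## Logic of the disconnections

**25 to 24.** The O–CH3 bond on O4 of ring A is cut. The free enol is acidic and would quench any enolate used to build ring A onto the chain, so it is masked until the end. Nothing is gained in skeleton. The forward step must be a dealkylation that leaves the ylidene lactone, the diene and both furans alone.

**24 to 21 and 19, through 23 and 22.** The C5=C1′ double bond is cut, first as loss of water across C5–C1′ and then as the C5–C1′ single bond. C5 is the only acidic carbon of 21, so ring A comes off as a one-step piece and the rest becomes a simple aldehyde. The forward steps must keep C2′ of 19 from enolizing and must give the (Z) geometry on elimination.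

**19 to 10 and 17, through 18.** After adjusting C1′ to the alcohol level, the C8′=C9′ double bond is cut. This divides the molecule near its middle into the difuran half and the chain half. An (E) alkene next to an aromatic ring suits a phosphonate olefination, and the (6′E) alkene travels intact in 17. The forward step must give (E) at the new bond, keep (6′E), react through the α-carbon of the allyl anion and tolerate an alkoxide.

**17 to 11 and 12, through 16, 15, 14 and 13.** The two C–H bonds that make C2′ a stereocenter are removed (back to the C2′=C3′ enal), then the C1′–O bond (back to a methyl group), then the C–P bond. Compound 11 already holds all ten chain carbons and the (6′E) alkene, so only one oxidation and one reduction are needed. The forward steps need site-selective oxidation of the terminal (E)-methyl group and face-selective reduction of the enal.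

**10 to 8, through 9.** Only the oxidation level at the future C9′ changes. The ester is what stabilizes the radical in the ring-forming step, so it is carried to this point and then adjusted.

**8 to 6, through 7.** The C3–C4 bond of ring B is cut, with re-addition of ethanol and return of the ring double bond to an exocyclic position. This places both substituents at β-carbons by construction and reduces the difuran to an acyclic bromoacetal holding one furan. The forward step needs ring closure to be faster than reduction of the radical, and then clean aromatization.

**6 to 4 and 3, through 5.** The acetal C–O bond to the propargylic oxygen and both C–Br bonds are cut. The two halves are a commodity acrylate and an alcohol. The forward step must keep electrophilic bromine away from ring C.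

**3 to 1 and 2.** The bond between C3 of ring C and the alkyne carbon is cut; both pieces are commercial. The forward step is a cross-coupling of a rather unreactive heteroaryl bromide.

**21 to 20.** The O–CH3 bond is cut back to the parent tetronic acid.

## Other disconnections considered

**Alternative 1:** The cut is in a carbocyclic precursor, not in the target: oxygen is inserted next to one of the two methyl-bearing carbons of meso ketone A2 (cis-2,6-dimethylcyclohexanone) to give lactone A1, (3S,7R)-3,7-dimethyloxepan-2-one. The forward key step is a Baeyer–Villiger monooxygenase with NADPH and O2 that selects one of the two enantiotopic acyl–carbon bonds.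
- In its favour: it creates the only stereocenter catalytically from a cheap achiral ketone. C3 of A1 maps directly onto C2′ (S), the acyl carbon onto C1′, and the carbinol carbon onto C6′.
- Against it here: the second stereocenter of A1 is destroyed when the carbinol is oxidized. The resulting methyl ketone must then be olefinated to the (6′E) alkene, where methyl ketones give modest selectivity; the chosen plan buys that geometry in 11. The trans isomer in commercial ketone has to be removed, and the α-stereocenter of A1 can enolize during ring opening.
- Comparison: it addresses only what steps 6 to 8 address and leaves ring B open. Both plans set C2′ with an enzyme. Selecting an enantiotopic group in a meso compound does not depend on trapping a configurationally labile aldehyde such as 16, so on robustness of the stereocenter it is the equal of the chosen plan or better. On step economy it is worse: ring opening, protection, oxidation, olefination and conversion into an olefination reagent would follow, against three steps in all to 17.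

**Alternative 2:** The cut is the C7′–C8′ single bond of the diene together with the C6′–CH3 bond. The forward key step is Cp2ZrCl2-mediated syn-methylalumination of alkyne A4, tert-butyldimethyl{[(2S)-2-methylhept-6-yn-1-yl]oxy}silane, with AlMe3, then Pd(PPh3)4-catalysed coupling of the alkenylalane with vinyl iodide A5, 3-(furan-3-ylmethyl)-4-[(E)-2-iodoethenyl]furan, to give silyl ether A3.
- In its favour: both geometries follow from mechanism (syn addition, then coupling with retention) and not from the selectivity of a carbonyl olefination. No delocalized allyl anion is involved. A5 could be made from 10 by an iodo-olefination with CHI3 and CrCl2, so it fits the same ring B construction.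
- Against it here: A4 needs its own synthesis with the stereocenter (auxiliary alkylation or chiral pool, several steps). AlMe3 is pyrophoric and used in excess, the iodo-olefination needs stoichiometric CrCl2, and A3 needs a desilylation that 18 does not.
- Comparison: on control of diene geometry it is better than step 9. On convergence it is equal. On step count and reagent burden it is worse by about three to four steps.

**Alternative 3:** The cut is the O1–C5 bond of ring A. The forward key step is AgNO3-catalysed 5-exo-dig attack of the carboxylic acid oxygen of enynoic acid A7 on the near alkyne carbon, which gives A6, the O-methyl ether of the target (the same compound as 24).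
- In its favour: the (Z) geometry follows from anti addition of oxygen and silver across the alkyne and protonolysis with retention. No base meets the ylidene lactone, and C2′ is propargylic in A7, not α to an aldehyde.
- Against it here: A7 is hard to reach. It needs a trisubstituted β-methoxy acrylic acid with the carboxyl group cis to the alkyne, attached to a chiral terminal alkyne made by homologation of 19. A 6-endo closure to a pyranone can compete. The methyl ether must still be cleaved.
- Comparison: on the C5=C1′ geometry and the safety of C2′ it is better than steps 12 and 13. On the last step it is equal. On step economy it is worse, with at least four steps from 19 to A6 against two to 24.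

Key step: step 3

Remarks on the chemistry:
- Assumption: 4-hydroxy-3-methylfuran-2(5H)-one (20) is taken as a catalogue compound; otherwise it comes in one operation from ethyl 2-methylacetoacetate by bromination and thermal lactonization.
- The structures of 6 and 8 are consistent with each other (C14H17BrO5 gives C12H12O4 after exchange of Br for H and loss of ethanol) and are kept unchanged.
- The improvement is in how 6 is assembled: the acrylate is brominated before the furyl alcohol is added, so no electrophilic bromine source ever meets ring C.

Step 1
Reactants: 1 3-bromofuran; 2 prop-2-yn-1-ol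
Product: 3 3-(furan-3-yl)prop-2-yn-1-ol
Conditions: PdCl2(PPh3)2 (2 mol %), CuI (4 mol %), i-Pr2NH, degassed, 60 °C
Reagents that add atoms: none
Why: Sonogashira coupling of a heteroaryl bromide with a terminal alkyne; the free hydroxyl is tolerated, and exclusion of oxygen suppresses oxidative dimerization of 2.

Step 2
Reactants: 4 ethyl (E)-3-ethoxyacrylate; 3 3-(furan-3-yl)prop-2-yn-1-ol
Product: 6 ethyl 2-bromo-3-ethoxy-3-{[3-(furan-3-yl)prop-2-yn-1-yl]oxy}propanoate (diastereomer mixture), via ethyl 2,3-dibromo-3-ethoxypropanoate 5 (not isolated)
Conditions: Br2 (0.98 equiv), CH2Cl2, −30 °C; then 3, 2,6-lutidine, −30 °C → rt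
Reagents that add atoms: bromine, BrBr
Why: Bromine adds across the enol ether to give the α-bromo ether 5, whose ether-activated bromide is replaced by the alcohol through an oxocarbenium ion (haloacetal formation of the Ueno–Stork type) while the α-ester bromide stays. Using slightly less than one equivalent of bromine and adding 3 only afterwards means the furan and the alkyne never meet free halogen; the hindered base takes up HBr.

Step 3
Reactants: 6 ethyl 2-bromo-3-ethoxy-3-{[3-(furan-3-yl)prop-2-yn-1-yl]oxy}propanoate
Product: 8 ethyl 4-(furan-3-ylmethyl)furan-3-carboxylate, via ethyl 2-ethoxy-4-(furan-3-ylmethylidene)oxolane-3-carboxylate 7 (not isolated)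
Conditions: Bu3SnH (1.2 equiv, syringe pump), AIBN (cat.), toluene (0.01 M), 80 °C; then p-TsOH·H2O (cat.), same flask, rt → 50 °C; KF work-up
Reagents that add atoms: none
Why: The tributylstannyl radical abstracts bromine from 6 to give an electrophilic α-ester radical, which adds to the near carbon of the electron-rich furyl alkyne and forms the bond between the future β-carbons C3 and C4 of ring B; the closest known reaction type is the Ueno–Stork haloacetal radical cyclization onto an alkyne followed by acid-promoted aromatization of the 2-alkoxy-4-alkylidene oxolane. The one ring closed is the oxolane that becomes ring B, in the 5-exo-dig mode; 6-endo closure would put the radical on a carbon without aryl stabilization, whereas exo closure gives a vinyl radical conjugated with ring C. That radical takes hydrogen from Bu3SnH and the chain goes on. No stereocenter needs control, because the alkene geometry and the two sp3 centres of 7 are erased on aromatization. p-TsOH then ionizes the acetal, ethanol is lost to give the 4,5-dihydrofuran-3-carboxylate, and a proton shift moves the exocyclic double bond into the ring, which leaves the CH2 bridge to ring C. The selectivity needed is cyclization over direct reduction of the stabilized radical; it is secured by slow addition of the stannane at high dilution, by the short tether with two oxygen atoms, and by the polarity match between an electrophilic radical and an electron-rich alkyne. The β,β′-pattern is fixed by construction, since the ester carbon and the alkyne carbon can only end as adjacent ring carbons away from oxygen.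

Step 4
Reactants: 8 ethyl 4-(furan-3-ylmethyl)furan-3-carboxylate
Product: 9 [4-(furan-3-ylmethyl)furan-3-yl]methanol
Conditions: i-Bu2AlH (2.5 equiv), CH2Cl2, −78 → 0 °C; aqueous KNaC4H4O6 work-up
Reagents that add atoms: none
Why: Full hydride reduction of a heteroaryl ester to the primary alcohol; stopping at the aldehyde is unreliable for furan esters, so the alcohol is taken deliberately.

Step 5
Reactants: 9 [4-(furan-3-ylmethyl)furan-3-yl]methanol
Product: 10 4-(furan-3-ylmethyl)furan-3-carbaldehyde
Conditions: MnO2 (activated, excess), CH2Cl2, rt
Reagents that add atoms: none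
Why: Heterogeneous oxidation of a furylmethyl (benzylic-type) alcohol that stops at the aldehyde and leaves both furans and the doubly activated CH2 bridge untouched.

Step 6
Reactants: 11 geranyl bromide, (2E)-1-bromo-3,7-dimethylocta-2,6-diene; 12 triethyl phosphite
Product: 13 diethyl [(2E)-3,7-dimethylocta-2,6-dien-1-yl]phosphonate
Conditions: neat, 130 °C, bromoethane distilled off
Reagents that add atoms: none
Why: Michaelis–Arbuzov reaction of a primary allylic bromide; direct displacement at C1 keeps the (2E) alkene in place.

Step 7
Reactants: 13 diethyl [(2E)-3,7-dimethylocta-2,6-dien-1-yl]phosphonate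
Product: 15 diethyl [(2E,6E)-3,7-dimethyl-8-oxoocta-2,6-dien-1-yl]phosphonate, via diethyl [(2E,6E)-8-hydroxy-3,7-dimethylocta-2,6-dien-1-yl]phosphonate 14 (not isolated)
Conditions: SeO2 (0.2 equiv), t-BuOOH, salicylic acid (cat.), CH2Cl2, rt; crude mixture then MnO2, CH2Cl2, rt
Reagents that add atoms: selenium dioxide, O=[Se]=O; tert-butyl hydroperoxide, CC(C)(C)OO (terminal oxidant that resupplies the oxygen)
Why: Allylic oxidation by an ene reaction and [2,3]-shift goes to the (E)-methyl group of the more electron-rich terminal alkene, as with other geranyl derivatives; the C2 alkene is deactivated by the phosphonate. MnO2 then brings the alcohol and aldehyde mixture to the enal alone.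

Step 8
Reactants: 15 diethyl [(2E,6E)-3,7-dimethyl-8-oxoocta-2,6-dien-1-yl]phosphonate
Product: 17 diethyl [(2E,7S)-8-hydroxy-3,7-dimethyloct-2-en-1-yl]phosphonate, via diethyl [(2E,7S)-3,7-dimethyl-8-oxooct-2-en-1-yl]phosphonate 16 (not isolated)
Conditions: fermenting baker's yeast (Saccharomyces cerevisiae), sucrose, H2O, 30 °C, substrate added in EtOH
Reagents that add atoms: none
Why: Whole-cell reduction of an (E)-α-methyl enal: the ene-reductase delivers hydride to the β-carbon and a proton to the α-carbon on the face that gives the (S)-2-methyl aldehyde, as in the known reductions of such enals made by terminal oxidation of terpenoids, and the alcohol dehydrogenase of the same cells reduces 16 before it can enolize. The isolated C2 alkene is not conjugated and is left alone.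

Step 9
Reactants: 17 diethyl [(2E,7S)-8-hydroxy-3,7-dimethyloct-2-en-1-yl]phosphonate; 10 4-(furan-3-ylmethyl)furan-3-carbaldehyde
Product: 18 (2S,6E,8E)-9-[4-(furan-3-ylmethyl)furan-3-yl]-2,6-dimethylnona-6,8-dien-1-ol
Conditions: 17, n-BuLi (2.1 equiv), THF–DMPU, −78 °C; then 10, −78 °C → rt; aqueous NH4Cl
Reagents that add atoms: none
Why: Horner–Wadsworth–Emmons olefination with an allylic phosphonate: the first equivalent of base makes the spectator alkoxide, the second the allyl anion, which attacks the aryl aldehyde through its α-carbon. Reversible addition and faster collapse of the adduct leading to the conjugated (E) alkene should favour (8E), and the (6E) alkene is carried over from 11.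

Step 10
Reactants: 18 (2S,6E,8E)-9-[4-(furan-3-ylmethyl)furan-3-yl]-2,6-dimethylnona-6,8-dien-1-ol
Product: 19 (2S,6E,8E)-9-[4-(furan-3-ylmethyl)furan-3-yl]-2,6-dimethylnona-6,8-dienal
Conditions: Dess–Martin periodinane, NaHCO3, CH2Cl2, 0 °C → rt; used at once
Reagents that add atoms: none
Why: Dess–Martin oxidation under buffered, near-neutral conditions, which should not enolize the α-methyl aldehyde and does not attack the diene or the furans.

Step 11
Reactants: 20 4-hydroxy-3-methylfuran-2(5H)-one (3-methyltetronic acid)
Product: 21 4-methoxy-3-methylfuran-2(5H)-one
Conditions: Me2SO4, K2CO3, acetone, reflux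
Reagents that add atoms: dimethyl sulfate, COS(=O)(=O)OC
Why: O-Alkylation of the tetronate anion with a hard methylating agent gives the vinylogous carbonate, which leaves C5–H as the only acidic position.

Step 12
Reactants: 21 4-methoxy-3-methylfuran-2(5H)-one; 19 (2S,6E,8E)-9-[4-(furan-3-ylmethyl)furan-3-yl]-2,6-dimethylnona-6,8-dienal
Product: 22 5-[(2S,6E,8E)-9-[4-(furan-3-ylmethyl)furan-3-yl]-1-hydroxy-2,6-dimethylnona-6,8-dien-1-yl]-4-methoxy-3-methylfuran-2(5H)-one (diastereomer mixture at C5 and C1′)
Conditions: 21, LiN(i-Pr)2, THF, −78 °C; then 19, −78 °C; AcOH quench at −78 °C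
Reagents that add atoms: none
Why: Aldol addition of the C5 lithium dienolate of a methyl tetronate to an aldehyde; at −78 °C addition should outrun proton transfer, so C2′ stays (S). The two new centres need no control because both are removed in step 13.

Step 13
Reactants: 22 5-[(2S,6E,8E)-9-[4-(furan-3-ylmethyl)furan-3-yl]-1-hydroxy-2,6-dimethylnona-6,8-dien-1-yl]-4-methoxy-3-methylfuran-2(5H)-one
Product: 24 (5Z)-5-[(2S,6E,8E)-9-[4-(furan-3-ylmethyl)furan-3-yl]-2,6-dimethylnona-6,8-dien-1-ylidene]-4-methoxy-3-methylfuran-2(5H)-one, via methanesulfonate of aldol adduct 23 (not isolated)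
Conditions: MsCl, Et3N, CH2Cl2, 0 °C; then DBU, 0 °C → rt
Reagents that add atoms: methanesulfonyl chloride, CS(=O)(=O)Cl (its atoms stay only in 23 and leave again on elimination)
Why: Mesylation, then E1cB elimination through the furanolate formed by removing the acidic C5–H. The (Z) isomer, with the chain next to the ring oxygen and away from the C4 methoxy group, is the more stable and the expected main product. The C2′–H is far less acidic than C5–H, so brief exposure to the amidine should leave the stereocenter intact.

Step 14
Reactants: 24 (5Z)-5-[(2S,6E,8E)-9-[4-(furan-3-ylmethyl)furan-3-yl]-2,6-dimethylnona-6,8-dien-1-ylidene]-4-methoxy-3-methylfuran-2(5H)-one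
Product: 25 (5Z)-5-[(2S,6E,8E)-9-[4-(furan-3-ylmethyl)furan-3-yl]-2,6-dimethylnona-6,8-dien-1-ylidene]-4-hydroxy-3-methylfuran-2(5H)-one (CNP0288126.1)
Conditions: NaSEt, DMF, rt; then cold 0.5 M HCl to pH 3, EtOAc
Reagents that add atoms: none
Why: SN2 demethylation of the vinylogous carbonate by a thiolate, with the tetronate anion as a good leaving group; the anion formed is no longer electrophilic, and brief cold acidification releases the target without harming the furans.

## Compound list

1 | 3-bromofuran | Brc1ccoc1 | starting material
2 | prop-2-yn-1-ol | OCC#C | starting material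
3 | 3-(furan-3-yl)prop-2-yn-1-ol | OCC#Cc1ccoc1 | intermediate
4 | ethyl (E)-3-ethoxyacrylate | CCO/C=C/C(=O)OCC | starting material
5 | ethyl 2,3-dibromo-3-ethoxypropanoate | CCOC(Br)C(Br)C(=O)OCC | intermediate (not isolated)
6 | ethyl 2-bromo-3-ethoxy-3-{[3-(furan-3-yl)prop-2-yn-1-yl]oxy}propanoate (diastereomer mixture) | CCOC(=O)C(Br)C(OCC)OCC#Cc1ccoc1 | intermediate
7 | ethyl 2-ethoxy-4-(furan-3-ylmethylidene)oxolane-3-carboxylate (isomer mixture) | CCOC(=O)C1C(OCC)OCC1=Cc1ccoc1 | intermediate (not isolated)
8 | ethyl 4-(furan-3-ylmethyl)furan-3-carboxylate | CCOC(=O)c1cocc1Cc1ccoc1 | intermediate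
9 | [4-(furan-3-ylmethyl)furan-3-yl]methanol | OCc1cocc1Cc1ccoc1 | intermediate
10 | 4-(furan-3-ylmethyl)furan-3-carbaldehyde | O=Cc1cocc1Cc1ccoc1 | intermediate
11 | geranyl bromide, (2E)-1-bromo-3,7-dimethylocta-2,6-diene | CC(C)=CCC/C(C)=C/CBr | starting material
12 | triethyl phosphite | CCOP(OCC)OCC | starting material
13 | diethyl [(2E)-3,7-dimethylocta-2,6-dien-1-yl]phosphonate | CC(C)=CCC/C(C)=C/CP(=O)(OCC)OCC | intermediate
14 | diethyl [(2E,6E)-8-hydroxy-3,7-dimethylocta-2,6-dien-1-yl]phosphonate | OC/C(C)=C/CC/C(C)=C/CP(=O)(OCC)OCC | intermediate (not isolated)
15 | diethyl [(2E,6E)-3,7-dimethyl-8-oxoocta-2,6-dien-1-yl]phosphonate | O=C/C(C)=C/CC/C(C)=C/CP(=O)(OCC)OCC | intermediate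
16 | diethyl [(2E,7S)-3,7-dimethyl-8-oxooct-2-en-1-yl]phosphonate | O=C[C@@H](C)CCC/C(C)=C/CP(=O)(OCC)OCC | intermediate (not isolated)
17 | diethyl [(2E,7S)-8-hydroxy-3,7-dimethyloct-2-en-1-yl]phosphonate | OC[C@@H](C)CCC/C(C)=C/CP(=O)(OCC)OCC | intermediate
18 | (2S,6E,8E)-9-[4-(furan-3-ylmethyl)furan-3-yl]-2,6-dimethylnona-6,8-dien-1-ol | OC[C@@H](C)CCC/C(C)=C/C=C/c1cocc1Cc1ccoc1 | intermediate
19 | (2S,6E,8E)-9-[4-(furan-3-ylmethyl)furan-3-yl]-2,6-dimethylnona-6,8-dienal | O=C[C@@H](C)CCC/C(C)=C/C=C/c1cocc1Cc1ccoc1 | intermediate
20 | 4-hydroxy-3-methylfuran-2(5H)-one | CC1=C(O)COC1=O | starting material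
21 | 4-methoxy-3-methylfuran-2(5H)-one | COC1=C(C)C(=O)OC1 | intermediate
22 | 5-[(2S,6E,8E)-9-[4-(furan-3-ylmethyl)furan-3-yl]-1-hydroxy-2,6-dimethylnona-6,8-dien-1-yl]-4-methoxy-3-methylfuran-2(5H)-one (diastereomer mixture) | COC1=C(C)C(=O)OC1C(O)[C@@H](C)CCC/C(C)=C/C=C/c1cocc1Cc1ccoc1 | intermediate
23 | methanesulfonate of 22 at the C1′ hydroxyl (diastereomer mixture) | COC1=C(C)C(=O)OC1C(OS(C)(=O)=O)[C@@H](C)CCC/C(C)=C/C=C/c1cocc1Cc1ccoc1 | intermediate (not isolated)
24 | (5Z)-5-[(2S,6E,8E)-9-[4-(furan-3-ylmethyl)furan-3-yl]-2,6-dimethylnona-6,8-dien-1-ylidene]-4-methoxy-3-methylfuran-2(5H)-one | CC1=C(OC)/C(=C/[C@@H](C)CCC/C(C)=C/C=C/c2cocc2Cc2ccoc2)OC1=O | intermediate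
25 | (5Z)-5-[(2S,6E,8E)-9-[4-(furan-3-ylmethyl)furan-3-yl]-2,6-dimethylnona-6,8-dien-1-ylidene]-4-hydroxy-3-methylfuran-2(5H)-one | CC1=C(O)/C(=C/[C@@H](C)CCC/C(C)=C/C=C/c2cocc2Cc2ccoc2)OC1=O | target

## Step count and least certain steps

Total step count: 14. Longest linear sequence: 10 steps (steps 1, 2, 3, 4, 5, 9, 10, 12, 13, 14, from 1 to 25). Steps 6 to 8 form a three-step branch that joins at step 9, and step 11 a one-step branch that joins at step 12.

**Step 3 (key step).** The most likely failure is hydrogen transfer from the stannane to the ester-stabilized radical before it closes the ring, because stabilized radicals cyclize more slowly; a second risk is acid-induced oligomerization of the furans during aromatization. The fallback forms the same C3–C4 bond by a polar, palladium-mediated route. It sets out from 2 and 1 and returns at 8. The potassium alkoxide of 2 (KOt-Bu, DMSO–THF) adds to diethyl (ethoxymethylene)malonate. The malonate anion formed then attacks the alkyne anti to the furyl–palladium species generated from 1 and Pd(PPh3)4 (zerovalent palladium), and reductive elimination gives diethyl (4Z)-2-ethoxy-4-(furan-3-ylmethylidene)oxolane-3,3-dicarboxylate F1. KOt-Bu in THF then removes one ethoxycarbonyl group, ethoxide leaves, and the double bond moves into the ring to give 8.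

**Step 2.** The most likely failure is dehydrobromination of 5 by the base before the alcohol captures it, or exchange of both alkoxy groups of the acetal, since the oxocarbenium ion can re-form. The fallback separates halogenation from acetal exchange. It sets out from 4 and returns at 6. Compound 4 is brominated as in step 2 and 5 is quenched with ethanol and 2,6-lutidine to give distillable ethyl 2-bromo-3,3-diethoxypropanoate F2. An excess of F2 is then exchanged with 3 under pyridinium p-toluenesulfonate catalysis in toluene, with ethanol removed under reduced pressure, to give 6.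

**Step 8.** The most likely failure is incomplete facial selectivity or slow turnover with a phosphonate-bearing substrate, or partial enolization of 16 before its reduction. The fallback sets the stereocenter by carboxylate-directed hydrogenation. It sets out from 15 and returns at 17. Oxidation of 15 with NaClO2, NaH2PO4 and 2-methylbut-2-ene gives (2E,6E)-8-(diethoxyphosphoryl)-2,6-dimethylocta-2,6-dienoic acid F3. Hydrogenation with Ru(OAc)2[(S)-H8-BINAP] in methanol gives (2S,6E)-8-(diethoxyphosphoryl)-2,6-dimethyloct-6-enoic acid F4; the ligand hand is taken from the sense expected for tiglic acid with this catalyst family and would be checked on a test run. Activation with isobutyl chloroformate and N-methylmorpholine gives the mixed anhydride F5 (not isolated), and NaBH4 in aqueous THF reduces it to 17 without touching the alkene or the phosphonate.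

**Step 9.** The most likely failure is loss of geometric purity: some (8Z) isomer, scrambling of the (6E) alkene in the delocalized allyl anion, or attack through the γ-carbon. Aggregation of the alkoxide-bearing dianion could also lower conversion. The fallback protects the hydroxyl and corrects geometry by equilibration. It sets out from 17 and returns at 18. Silylation with tert-butyldiphenylsilyl chloride and imidazole gives diethyl [(2E,7S)-8-[(tert-butyldiphenylsilyl)oxy]-3,7-dimethyloct-2-en-1-yl]phosphonate F6. Olefination of 10 with one equivalent of n-BuLi gives tert-butyl{[(2S,6E,8E)-9-[4-(furan-3-ylmethyl)furan-3-yl]-2,6-dimethylnona-6,8-dien-1-yl]oxy}diphenylsilane F7, in which any (8Z) isomer is equilibrated with a trace of iodine in daylight. Bu4NF in THF then gives 18.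

**Step 14.** The most likely failure is reversible conjugate addition of the thiolate to the ylidene lactone, which could scramble the (Z) geometry or replace the C4 methoxy group by an alkylthio group, together with base-mediated erosion at C2′. The fallback uses an enol ether that is cleaved under neutral conditions. It sets out from 20 and 19 and returns at 25. Mitsunobu reaction of 20 with allyl alcohol (PPh3, diisopropyl azodicarboxylate) gives 4-(allyloxy)-3-methylfuran-2(5H)-one F8. Its lithium dienolate (LiN(i-Pr)2, THF, −78 °C) adds to 19 to give the aldol adduct F9. MsCl and Et3N give its methanesulfonate F10 (not isolated), and DBU gives the (5Z)-ylidene allyl ether F11. Pd(PPh3)4 (zerovalent palladium) with morpholine in THF at rt transfers the allyl group to the amine and releases 25.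

## Further compounds

F1 | step 3 | diethyl (4Z)-2-ethoxy-4-(furan-3-ylmethylidene)oxolane-3,3-dicarboxylate | CCOC(=O)C1(C(=O)OCC)C(OCC)OC/C1=C\c1ccoc1
F2 | step 2 | ethyl 2-bromo-3,3-diethoxypropanoate | CCOC(=O)C(Br)C(OCC)OCC
F3 | step 8 | (2E,6E)-8-(diethoxyphosphoryl)-2,6-dimethylocta-2,6-dienoic acid | OC(=O)/C(C)=C/CC/C(C)=C/CP(=O)(OCC)OCC
F4 | step 8 | (2S,6E)-8-(diethoxyphosphoryl)-2,6-dimethyloct-6-enoic acid | OC(=O)[C@@H](C)CCC/C(C)=C/CP(=O)(OCC)OCC
F5 | step 8 | isobutyl carbonic anhydride of F4 | CC(C)COC(=O)OC(=O)[C@@H](C)CCC/C(C)=C/CP(=O)(OCC)OCC
F6 | step 9 | diethyl [(2E,7S)-8-[(tert-butyldiphenylsilyl)oxy]-3,7-dimethyloct-2-en-1-yl]phosphonate | CC(C)(C)[Si](c1ccccc1)(c1ccccc1)OC[C@@H](C)CCC/C(C)=C/CP(=O)(OCC)OCC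
F7 | step 9 | tert-butyl{[(2S,6E,8E)-9-[4-(furan-3-ylmethyl)furan-3-yl]-2,6-dimethylnona-6,8-dien-1-yl]oxy}diphenylsilane | CC(C)(C)[Si](c1ccccc1)(c1ccccc1)OC[C@@H](C)CCC/C(C)=C/C=C/c1cocc1Cc1ccoc1
F8 | step 14 | 4-(allyloxy)-3-methylfuran-2(5H)-one | C=CCOC1=C(C)C(=O)OC1
F9 | step 14 | 4-(allyloxy)-5-[(2S,6E,8E)-9-[4-(furan-3-ylmethyl)furan-3-yl]-1-hydroxy-2,6-dimethylnona-6,8-dien-1-yl]-3-methylfuran-2(5H)-one (diastereomer mixture) | C=CCOC1=C(C)C(=O)OC1C(O)[C@@H](C)CCC/C(C)=C/C=C/c1cocc1Cc1ccoc1
F10 | step 14 | methanesulfonate of F9 at the C1′ hydroxyl | C=CCOC1=C(C)C(=O)OC1C(OS(C)(=O)=O)[C@@H](C)CCC/C(C)=C/C=C/c1cocc1Cc1ccoc1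
F11 | step 14 | (5Z)-4-(allyloxy)-5-[(2S,6E,8E)-9-[4-(furan-3-ylmethyl)furan-3-yl]-2,6-dimethylnona-6,8-dien-1-ylidene]-3-methylfuran-2(5H)-one | CC1=C(OCC=C)/C(=C/[C@@H](C)CCC/C(C)=C/C=C/c2cocc2Cc2ccoc2)OC1=O
A1 | alternative 1 | (3S,7R)-3,7-dimethyloxepan-2-one | C[C@H]1CCC[C@@H](C)OC1=O
A2 | alternative 1 | cis-2,6-dimethylcyclohexanone (meso) | C[C@H]1CCC[C@@H](C)C1=O
A3 | alternative 2 | tert-butyl{[(2S,6E,8E)-9-[4-(furan-3-ylmethyl)furan-3-yl]-2,6-dimethylnona-6,8-dien-1-yl]oxy}dimethylsilane | CC(C)(C)[Si](C)(C)OC[C@@H](C)CCC/C(C)=C/C=C/c1cocc1Cc1ccoc1
A4 | alternative 2 | tert-butyldimethyl{[(2S)-2-methylhept-6-yn-1-yl]oxy}silane | CC(C)(C)[Si](C)(C)OC[C@@H](C)CCCC#C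
A5 | alternative 2 | 3-(furan-3-ylmethyl)-4-[(E)-2-iodoethenyl]furan | I/C=C/c1cocc1Cc1ccoc1
A6 | alternative 3 | (5Z)-5-[(2S,6E,8E)-9-[4-(furan-3-ylmethyl)furan-3-yl]-2,6-dimethylnona-6,8-dien-1-ylidene]-4-methoxy-3-methylfuran-2(5H)-one (same compound as 24) | CC1=C(OC)/C(=C/[C@@H](C)CCC/C(C)=C/C=C/c2cocc2Cc2ccoc2)OC1=O
A7 | alternative 3 | (2E,6S,10E,12E)-13-[4-(furan-3-ylmethyl)furan-3-yl]-3-methoxy-2,6,10-trimethyltrideca-2,10,12-trien-4-ynoic acid | OC(=O)/C(C)=C(/OC)C#C[C@@H](C)CCC/C(C)=C/C=C/c1cocc1Cc1ccoc1
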